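## Structural features

The target is a pterocarpan. A chroman (ring B: O5, C6, C6a, C11a, C11b, C4a) and a dihydrobenzofuran (ring C: C6a, C6b, C10a, O11, C11a) share the C6a–C11a bond and sit between two resorcinol-type arenes, rings A and D. Ring A carries an angular 2,2-dimethyl-2H-pyran (ring E) fused at C3–C4 with its oxygen on C3. Ring D carries a 3-hydroxy-2,2-dimethyl-3,4-dihydro-2H-pyran (ring F) fused at C9–C10 with its oxygen on C9, so both halves have the same oxygenation and prenylation pattern.

There are three stereocentres. C6a (R) and C11a (R) are adjacent and cis at the B/C fusion; the ring F carbinol (R) is separated from them by ring D.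

The fragile sites are:
- the C11a–O11 benzylic ether, which ionises in acid because ring A has oxygen ortho (O5) and para (ring E oxygen) to C11b;
- the styrene-like double bond of ring E (acid, oxidants, hydrogenation, radical addition);
- the H-6a/H-11a pair, whose loss gives an aromatic benzofuran.

The real difficulty is absolute control of C6a, a tertiary benzylic carbon with no heteroatom, together with C11a, without hydrogenation or strong acid. The plan exploits two facts: ring B is the chroman of a salicylaldehyde (C11a is the aldehyde carbon, O5 the phenol oxygen), and C6a bears only ring D and hydrogen. A nitro group on C6a makes that carbon nucleophilic toward C11a, holds it as a non-epimerisable quaternary centre while ring C closes, and is then exchanged for hydrogen.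

## Logic of the disconnections

**16 to 15.** The C6a–H bond is replaced by C6a–NO2. This turns the only heteroatom-free stereocentre into a quaternary carbon that nitronate chemistry can build. No atoms are saved, but polar bond formation at C6a becomes possible. The forward step must return hydrogen to the face the nitro group occupied; the cis B/C fusion enforces this for a planar C6a radical.

**15 to 13 (through 14).** The O11–C11a aryl ether bond is cut, opening ring C to a benzylic carbinol and an O11 phenol masked as an acetal. C11a is doubly activated (O5 ortho, ring E oxygen para), so the bond can form by ionisation and capture. The gain is one ring and one stereocentre that need no earlier control. The demand is an acid strong enough to ionise next to a nitro group yet mild toward the ring E alkene.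

**13 to 3 and 12.** Ring B is opened at O5–C6 and C6a–C11a, a retro-Henry and retro-oxa-Michael pair. This divides the pentacycle into two bicyclic halves of equal size, and 12 is itself derived from 3. The forward step must add oxygen to the CH2 terminus of 12 and then choose one face of the nitronate in the C–C bond formation.

**12 to 11, 10, and 8 with 9.** Compound 12 is too prone to polymerise to be stored, so it is traced to acetate 11 and released by elimination. The C6–C6a bond of 10 is cut as a nitroaldol with 9. The demands are mono-hydroxymethylation and an acetylation that does not trigger early elimination.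

**8 to 7 to 6.** The C–N bond is cut to a benzylic bromide and then a benzylic alcohol. Nothing is gained in size, but the nitro carbon is traced to the formyl carbon of 3. The demand is N-alkylation of the ambident nitrite on a very electron-rich benzylic halide.

**6 to 5 to 4.** The C4–H bond of ring F and the carbinol stereocentre are traced to an epoxide of the ring E-type alkene, and the hydroxymethyl group to the formyl group. One hydride reagent does both reductions. The demands are facial selectivity in the epoxidation and hydride attack at the benzylic carbon only. The ring F hydroxyl is carried free from 6 to 16, because every later reagent discriminates against a hindered secondary alcohol.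

**4 to 3 to 1 and 2.** The acetal O–C bond is cut, then the pyran C–C and C–O bonds. The aromatic core and the five-carbon unit become two commodity chemicals. The demand is annulation at the carbon between the two hydroxyls of 1.

## Other disconnections considered

**Alternative 1:** The cut is O11–C11a together with the C6a–H bond. The precursor is the flat isoflav-3-ene A1, and a chiral BINOL-derived phosphoric acid (or N-triflyl phosphoramide) would protonate C6a and let O11 add to C11a of the bound quinone methide, giving A2.
- In favour: the step is an isomerisation with no reagent and no by-product, it sets both ring-fusion centres at once, and it needs neither a nitro group nor tin. On atom economy and on reaching the final oxidation level directly it is better than the chosen plan.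
- Against: a free phenol para to C11a is needed to reach the quinone methide, so ring E cannot be present and must be annulated onto A2 with 2 afterwards (C4 against C2 regiochemistry on a sensitive pterocarpan). C6a is set in a proton transfer to a trisubstituted styrene, or by selective capture of equilibrating ion pairs. A2 keeps the para phenol and could re-open under the same acid.
- Comparison: on structure, A1 is simpler to assemble than 11, so it is the equal or the better. On mechanism, both plans trap the same C11a cation with O11 (equal), but the chosen plan fixes C6a in a C–C bond formation as a quaternary carbon, which is more secure than a reversible C–H formation. On step economy the two are comparable, since the saved denitration is offset by the late ring E annulation.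

**Alternative 2:** The cut removes three bonds of arene D (C10a–C10, C9–C8, C10a–C6b). Photochemical Wolff rearrangement of diazo enone A3 would give a vinylketene that combines with siloxyalkyne A4 by cycloaddition, ring opening and electrocyclic closure to give A5.
- In favour: the route is convergent, the substitution pattern of ring D is fixed by the pericyclic cascade, and the reaction type is well established. On precedent it is better than the chosen key step. C6a enters as a preformed centre in A3 that cannot epimerise.
- Against: ring D is an ordinary resorcinol pattern that 1 supplies directly. A5 has no oxygen at C11a, so ring C needs an oxidative closure. Ring F must be closed from the acetonide with six- against five-membered ring selectivity, ring E must be added with 2, and two silyl ethers must be removed. Diazo and photochemical handling add hazard.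
- Comparison: on structure, it builds the part that is easiest to buy. On mechanism, it is reliable and sets no stereocentre itself. On step economy it is clearly longer than the chosen plan.

**Alternative 3:** The cut is C6a–C11a by a 1,5 C–H insertion. Under Rh2(S-PTTL)4 the aryldiazoacetate A6 would lose N2 and the carbene would insert into the O11 benzylic ether C–H to give the cis ester A7.
- In favour: it forms the same bond as the chosen plan and sets C6a and C11a directly in the cis relationship, with rings E and F already present and no stereochemical relay. The catalyst class has close precedent for cis-2-aryl-2,3-dihydrobenzofuran-3-carboxylates, so on precedent it is better than the chosen key step. It is also tin-free.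
- Against: C6a in A7 is a benzylic ester α-carbon cis to an aryl group and can epimerise to trans until the ester is reduced. Ring B still has to be closed (ester reduction, O5 desilylation, Mitsunobu etherification) and the carbinol desilylated. A6 needs a one-carbon homologation on ring D, an O11 benzylation with a labile electron-rich benzyl unit and a diazo transfer. The electrophilic carbene also faces the ring E alkene.
- Comparison: on structure, it is the same bond made with opposite polarity, and both plans draw both halves from 3 (equal on convergence). On mechanism, one concerted insertion is simpler than a domino that depends on a reversible aldol, but the chosen plan has the more robust C6a centre. On step economy the chosen plan needs two steps after the key step against four.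

Key step: step 9

Remarks on the chemistry (assumptions):
- Formaldehyde 9 is dosed as paraformaldehyde, which depolymerises under the basic conditions of step 7.
- Any hydride that opens the epoxide of 5 reduces its aldehyde first, so the two reductions are one step.
- An acetate leaving group releases one equivalent of acetic acid, which would protonate the catalyst amine after a single turnover, so step 9 includes a stoichiometric insoluble base.
- The salen complex in step 3 is (R,R)-[N,N'-bis(3,5-di-tert-butylsalicylidene)cyclohexane-1,2-diaminato]manganese chloride.

## Route

Step 1
Reactants: 1 2,4-dihydroxybenzaldehyde; 2 3-methylbut-2-enal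
Product: 3 5-hydroxy-2,2-dimethyl-2H-chromene-6-carbaldehyde
Conditions: pyridine, 140 °C, sealed tube
Reagents that add atoms: none
Why: Phenol–enal chromene annulation (Knoevenagel-type condensation at C3, then oxa-6π electrocyclisation of the ortho-quinone methide); the 2-hydroxyl is tied to the formyl group by a hydrogen bond, so the carbon between the two oxygens attacks and the 4-oxygen closes the pyran, which should give the angular isomer 3 as the main product.

Step 2
Reactants: 3 5-hydroxy-2,2-dimethyl-2H-chromene-6-carbaldehyde
Product: 4 5-(methoxymethoxy)-2,2-dimethyl-2H-chromene-6-carbaldehyde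
Conditions: NaH, MOMCl, DMF, 0 °C to rt
Reagents that add atoms: chloromethyl methyl ether, COCCl
Why: Williamson-type O-alkylation of the sodium phenoxide; the acetal masks O11 through the hydridic, nucleophilic and basic steps ahead and later leaves under the same acid that closes ring C.

Step 3
Reactants: 4 5-(methoxymethoxy)-2,2-dimethyl-2H-chromene-6-carbaldehyde
Product: 5 (3R,4R)-3,4-epoxy-5-(methoxymethoxy)-2,2-dimethylchromane-6-carbaldehyde
Conditions: (R,R)-[N,N'-bis(3,5-di-tert-butylsalicylidene)cyclohexane-1,2-diaminato]manganese chloride (4 mol%), 4-phenylpyridine N-oxide, aq. NaOCl (pH 11.3), CH2Cl2, 0 °C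
Reagents that add atoms: sodium hypochlorite, [Na+].[O-]Cl
Why: Jacobsen epoxidation of a 2,2-dimethylchromene, the best substrate class for this catalyst; the (R,R) complex is expected to give the (3R,4R) epoxide, and the formyl group, kept at the aldehyde level on purpose, withdraws enough electron density to keep the benzylic epoxide from ionising.

Step 4
Reactants: 5 (3R,4R)-3,4-epoxy-5-(methoxymethoxy)-2,2-dimethylchromane-6-carbaldehyde
Product: 6 (3R)-6-(hydroxymethyl)-5-(methoxymethoxy)-2,2-dimethylchroman-3-ol
Conditions: LiAlH4, THF, 0 °C to rt; aq. potassium sodium tartrate
Reagents that add atoms: none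
Why: Hydride reduction: LiAlH4 reduces the aldehyde and opens the epoxide by SN2 attack at the benzylic C4 (C3 is shielded by the adjacent gem-dimethyl carbon), so the C3–O bond is untouched, the (3R) carbinol is retained and C4 becomes a methylene group.

Step 5
Reactants: 6 (3R)-6-(hydroxymethyl)-5-(methoxymethoxy)-2,2-dimethylchroman-3-ol
Product: 7 (3R)-6-(bromomethyl)-5-(methoxymethoxy)-2,2-dimethylchroman-3-ol
Conditions: CBr4, PPh3, 2,6-lutidine (cat.), CH2Cl2, 0 °C; used crude at once
Reagents that add atoms: carbon tetrabromide, BrC(Br)(Br)Br
Why: Appel bromination; the primary benzylic hydroxyl should react far faster than the neopentyl-type secondary carbinol, and the neutral conditions spare the acetal.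

Step 6
Reactants: 7 (3R)-6-(bromomethyl)-5-(methoxymethoxy)-2,2-dimethylchroman-3-ol
Product: 8 (3R)-5-(methoxymethoxy)-2,2-dimethyl-6-(nitromethyl)chroman-3-ol
Conditions: NaNO2, urea, phloroglucinol, DMF, −20 °C, dark
Reagents that add atoms: sodium nitrite, [Na+].[O-]N=O
Why: Kornblum nitrite displacement under SN2 conditions (dipolar aprotic solvent, low temperature, no silver) to favour N-alkylation of the ambident nitrite; urea dissolves the salt and phloroglucinol intercepts the nitrite ester by-product.

Step 7
Reactants: 8 (3R)-5-(methoxymethoxy)-2,2-dimethyl-6-(nitromethyl)chroman-3-ol; 9 formaldehyde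
Product: 10 (3R)-6-(2-hydroxy-1-nitroethyl)-5-(methoxymethoxy)-2,2-dimethylchroman-3-ol (both epimers at the nitro carbon)
Conditions: (CH2O)n (1.05 equiv), DBU (5 mol%), THF, 0 °C; AcOH quench
Reagents that add atoms: none
Why: Henry (nitroaldol) addition of the acidic benzylic nitronate to formaldehyde; one equivalent of aldehyde and the ortho substituent should hold the reaction at mono-hydroxymethylation, and the new centre is left uncontrolled because it becomes sp2 in step 9.

Step 8
Reactants: 10 (3R)-6-(2-hydroxy-1-nitroethyl)-5-(methoxymethoxy)-2,2-dimethylchroman-3-ol
Product: 11 2-[(3R)-3-hydroxy-5-(methoxymethoxy)-2,2-dimethylchroman-6-yl]-2-nitroethyl acetate (both epimers at the nitro carbon)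
Conditions: AcCl, 2,4,6-collidine, CH2Cl2, −78 °C; cold aq. citric acid quench
Reagents that add atoms: acetyl chloride, CC(=O)Cl
Why: Selective acetylation of a primary alcohol with acetyl chloride and a hindered pyridine base at low temperature; the hindered secondary carbinol should not react, and proton abstraction from carbon is too slow at this temperature for early elimination.

Step 9
Reactants: 3 5-hydroxy-2,2-dimethyl-2H-chromene-6-carbaldehyde (1.2 equiv); 11 2-[(3R)-3-hydroxy-5-(methoxymethoxy)-2,2-dimethylchroman-6-yl]-2-nitroethyl acetate
Product: 13 (3S,4R)-3-[(3R)-3-hydroxy-5-(methoxymethoxy)-2,2-dimethylchroman-6-yl]-8,8-dimethyl-3-nitro-3,4-dihydro-2H,8H-pyrano[2,3-f]chromen-4-ol, via nitroalkene 12 (not isolated)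
Conditions: 1-[3,5-bis(trifluoromethyl)phenyl]-3-[(8α,9S)-6'-methoxycinchonan-9-yl]thiourea (10 mol%), powdered NaHCO3 (2 equiv), toluene, −20 to 0 °C, slow addition of 11; AcOH quench
Reagents that add atoms: none
Why: Proposed new method: the quinuclidine nitrogen of the catalyst removes the acidic benzylic nitro C–H of 11 and acetate leaves (E1cB), releasing 12 slowly while NaHCO3 takes up the acetic acid so the amine turns over; the catalyst-bound phenoxide of 3 then adds through oxygen to the unsubstituted CH2 terminus of 12, and the thiourea-held nitronate attacks the ortho aldehyde in a 6-exo-trig Henry closure of ring B. The closest known reaction type is the amine–thiourea-catalysed oxa-Michael/Henry domino of salicylaldehydes with 2-aryl-1-nitroethenes; it has not been shown for 1-aryl-1-nitroethenes, where the Michael step creates no stereocentre and all induction must come from the C–C bond formation. C6a (C3 of the new chroman) is set in that Henry step by the catalyst, whose thiourea holds the planar nitronate while the protonated quinuclidine activates the aldehyde; the quinine-derived catalyst is the first choice and its quinidine-derived pseudoenantiomer the alternative, and which of them gives the (3S) series must be settled in the first run. C11a (C4) is expected to form with hydroxyl cis to nitro and trans to the bulky aryl group (O–H···O2N hydrogen bond, reversible aldol), but its configuration is erased in step 10. The step needs chemoselectivity for the phenol over the hindered ring F carbinol, which the difference in acidity secures, and dehydration to a nitrochromene is impossible because C3 carries no hydrogen. The resident (R) carbinol makes the two C3 epimers diastereomers, so the minor one can be detected and removed. Low temperature and an acidic quench are needed so that retro-Henry equilibration does not erode the kinetic selectivity.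

Step 10
Reactants: 13 (3S,4R)-3-[(3R)-3-hydroxy-5-(methoxymethoxy)-2,2-dimethylchroman-6-yl]-8,8-dimethyl-3-nitro-3,4-dihydro-2H,8H-pyrano[2,3-f]chromen-4-ol
Product: 15 (6aS,11aS)-6a-nitro analogue of target 16 (NO2 on C6a cis to H-11a; rings A to F complete; free ring F carbinol), via phenol 14 (not isolated)
Conditions: HCl (1.25 M in MeOH), THF, 45 °C
Reagents that add atoms: none
Why: Acetal methanolysis frees the O11 phenol (14); acid then ionises the C11a hydroxyl to a benzylic cation stabilised by O5 (ortho) and the ring E oxygen (para), and O11 captures it in a 5-exo closure, the classical isoflavan-4-ol to pterocarpan cyclisation. Only the cis B/C fusion is accessible, so C11a is set by the fixed C6a centre whatever the carbinol configuration, and the nitro-bearing carbon has no hydrogen to lose.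

Step 11
Reactants: 15 (6aS,11aS)-6a-nitro analogue of target 16
Product: 16 target CNP0126417.1, (6aR,11aR)-pterocarpan with ring E fused at C3–C4 and ring F fused at C9–C10, (R)-carbinol
Conditions: Bu3SnH (1.5 equiv), AIBN (0.2 equiv), toluene, 90 °C
Reagents that add atoms: none
Why: Radical denitration of a tertiary benzylic nitro compound with tin hydride (stannyl radical adds to a nitro oxygen, the C–N bond fragments, hydrogen is transferred to the C6a radical); hydrogen can reach the planar benzylic radical only on the face that keeps rings B and C cis-fused, so nitro is replaced with retention and the (6aR,11aR) target should result.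

## Compound list

1 | 2,4-dihydroxybenzaldehyde | O=Cc1ccc(O)cc1O | starting material
2 | 3-methylbut-2-enal | CC(C)=CC=O | starting material
3 | 5-hydroxy-2,2-dimethyl-2H-chromene-6-carbaldehyde | CC1(C)C=Cc2c(O1)ccc(C=O)c2O | intermediate
4 | 5-(methoxymethoxy)-2,2-dimethyl-2H-chromene-6-carbaldehyde | CC1(C)C=Cc2c(O1)ccc(C=O)c2OCOC | intermediate
5 | (3R,4R)-3,4-epoxy-5-(methoxymethoxy)-2,2-dimethylchromane-6-carbaldehyde | COCOc1c(C=O)ccc2OC(C)(C)[C@@H]3O[C@@H]3c12 | intermediate
6 | (3R)-6-(hydroxymethyl)-5-(methoxymethoxy)-2,2-dimethylchroman-3-ol | COCOc1c(CO)ccc2OC(C)(C)[C@H](O)Cc12 | intermediate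
7 | (3R)-6-(bromomethyl)-5-(methoxymethoxy)-2,2-dimethylchroman-3-ol | COCOc1c(CBr)ccc2OC(C)(C)[C@H](O)Cc12 | intermediate
8 | (3R)-5-(methoxymethoxy)-2,2-dimethyl-6-(nitromethyl)chroman-3-ol | COCOc1c(C[N+](=O)[O-])ccc2OC(C)(C)[C@H](O)Cc12 | intermediate
9 | formaldehyde (dosed as paraformaldehyde) | C=O | starting material
10 | (3R)-6-(2-hydroxy-1-nitroethyl)-5-(methoxymethoxy)-2,2-dimethylchroman-3-ol, both epimers at the nitro carbon | COCOc1c(C(CO)[N+](=O)[O-])ccc2OC(C)(C)[C@H](O)Cc12 | intermediate
11 | 2-[(3R)-3-hydroxy-5-(methoxymethoxy)-2,2-dimethylchroman-6-yl]-2-nitroethyl acetate, both epimers at the nitro carbon | COCOc1c(C(COC(C)=O)[N+](=O)[O-])ccc2OC(C)(C)[C@H](O)Cc12 | intermediate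
12 | (3R)-5-(methoxymethoxy)-2,2-dimethyl-6-(1-nitroethenyl)chroman-3-ol | C=C([N+](=O)[O-])c1ccc2OC(C)(C)[C@H](O)Cc2c1OCOC | intermediate (not isolated)
13 | (3S,4R)-3-[(3R)-3-hydroxy-5-(methoxymethoxy)-2,2-dimethylchroman-6-yl]-8,8-dimethyl-3-nitro-3,4-dihydro-2H,8H-pyrano[2,3-f]chromen-4-ol (hydroxyl cis to nitro) | CC1(C)C=Cc2c(O1)ccc1c2OC[C@@]([N+](=O)[O-])(c2ccc3OC(C)(C)[C@H](O)Cc3c2OCOC)[C@@H]1O | intermediate
14 | (3S,4R)-3-[(3R)-3,5-dihydroxy-2,2-dimethylchroman-6-yl]-8,8-dimethyl-3-nitro-3,4-dihydro-2H,8H-pyrano[2,3-f]chromen-4-ol | CC1(C)C=Cc2c(O1)ccc1c2OC[C@@]([N+](=O)[O-])(c2ccc3OC(C)(C)[C@H](O)Cc3c2O)[C@@H]1O | intermediate (not isolated)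
15 | (6aS,11aS)-6a-nitropterocarpan with ring E (2,2-dimethyl-2H-pyran on C3–C4, oxygen on C3) and ring F ((R)-3-hydroxy-2,2-dimethyl-3,4-dihydro-2H-pyran on C9–C10, oxygen on C9); nitro cis to H-11a | CC1(C)C=Cc2c(ccc3c2OC[C@@]2([N+](=O)[O-])c4ccc5c(c4O[C@@H]32)C[C@@H](O)C(C)(C)O5)O1 | intermediate
16 | CNP0126417.1, the (6aR,11aR)-pterocarpan with the same rings E and F, (R)-carbinol, H-6a cis to H-11a | CC1(C)C=Cc2c(ccc3c2OC[C@H]2c4ccc5c(c4O[C@@H]32)C[C@@H](O)C(C)(C)O5)O1 | target

## Step count and least certain steps

Total step count: 11. Longest linear sequence: 11 steps (1 to 3 to 4 to 5 to 6 to 7 to 8 to 10 to 11 to 13 to 15 to 16; compound 3 also enters again at step 9).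

**Step 9 (key step).** The most likely failure is poor facial discrimination of the planar nitronate in the ring-closing Henry step, or erosion of it by retro-Henry reopening and reclosure. The catalyst must control a C–C bond formation for which this acceptor class has no precedent. A second risk is anionic oligomerisation of the released nitroalkene.
Fallback (known reactions, stepwise, starting from 3 and 10 and returning at 13): Mitsunobu etherification of the phenol of 3 with the primary hydroxyl of 10 (PPh3, diisopropyl azodicarboxylate, THF, 0 °C) should give the aryl ether aldehyde 5-{2-[(3R)-3-hydroxy-5-(methoxymethoxy)-2,2-dimethylchroman-6-yl]-2-nitroethoxy}-2,2-dimethyl-2H-chromene-6-carbaldehyde F1. Direct substitution and elimination followed by phenol addition converge on this same ether. A catalytic amine base (DBU, THF, 0 °C) should then close ring B by intramolecular Henry reaction to 13 together with its C3 epimer. The two are diastereomers because of the ring F carbinol; they would be separated, and the unwanted one returned to the base for retro-Henry equilibration.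

**Step 6.** The likely failure is O-alkylation of nitrite and ionisation of the very electron-rich benzylic bromide (solvolysis, self-alkylation, participation of the neighbouring acetal), because the ortho and para oxygens push the substitution toward an SN1 course.
Fallback (starting from 6 and returning at 8): MnO2 in CH2Cl2 should oxidise only the benzylic alcohol to (3R)-3-hydroxy-5-(methoxymethoxy)-2,2-dimethylchromane-6-carbaldehyde F2. NH2OH·HCl with NaOAc in EtOH should give its (E)-oxime F3. Buffered peroxytrifluoroacetic acid (urea–hydrogen peroxide, trifluoroacetic anhydride, Na2HPO4, MeCN, 0 °C) should oxidise the oxime to the arylnitromethane 8. No benzylic cation is involved.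

**Step 10.** The likely failure is sluggish ionisation of the C11a hydroxyl, because the adjacent nitro group destabilises the cation. Forcing the acid would then cause hydration or oligomerisation at the ring E double bond.
Fallback (starting from 13, through 14, returning at 15; no compound outside the list is made, F0): the same methanolic HCl at 0 to 20 °C should stop at phenol 14, which would be isolated. Intramolecular Mitsunobu etherification (PPh3, diisopropyl azodicarboxylate, THF, 0 °C) would close ring C by SN2 attack of O11 with inversion at C11a. The expected Henry diastereomer (hydroxyl trans to the aryl group) permits this.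

**Step 11.** The likely failure is addition of the stannyl radical to the ring E double bond, or fragmentation of the C6a radical with loss of an aryloxy radical before hydrogen transfer, because both ring oxygens are β to the radical centre.
Fallback (starting from 15 and returning at 16; no compound outside the list is made, F0): tin-free denitration by photoinduced electron transfer from 1-benzyl-1,4-dihydronicotinamide (irradiation above 350 nm, MeCN, rt). The nitro radical anion expels nitrite and the dihydropyridine delivers hydrogen to the same cis-locked C6a radical, with no stannyl radical present to attack the alkene. This fallback does not address the fragmentation risk, since the dihydropyridine is a slower hydrogen donor than the tin hydride.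

## Further compounds

F1 | step 9 | 5-{2-[(3R)-3-hydroxy-5-(methoxymethoxy)-2,2-dimethylchroman-6-yl]-2-nitroethoxy}-2,2-dimethyl-2H-chromene-6-carbaldehyde (both epimers at the nitro carbon) | CC1(C)C=Cc2c(O1)ccc(C=O)c2OCC([N+](=O)[O-])c1ccc2OC(C)(C)[C@H](O)Cc2c1OCOC
F2 | step 6 | (3R)-3-hydroxy-5-(methoxymethoxy)-2,2-dimethylchromane-6-carbaldehyde | COCOc1c(C=O)ccc2OC(C)(C)[C@H](O)Cc12
F3 | step 6 | (E)-oxime of (3R)-3-hydroxy-5-(methoxymethoxy)-2,2-dimethylchromane-6-carbaldehyde | COCOc1c(/C=N/O)ccc2OC(C)(C)[C@H](O)Cc12
F0 | step 10 | none | none
F0 | step 11 | none | none
A1 | alternative 1 | 3-[(3R)-3,5-dihydroxy-2,2-dimethylchroman-6-yl]-2H-chromen-7-ol | Oc1ccc2C=C(COc2c1)c1ccc2OC(C)(C)[C@H](O)Cc2c1O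
A2 | alternative 1 | (6aR,11aR)-3-hydroxypterocarpan with ring F, (R)-carbinol, lacking ring E | Oc1ccc2c(c1)OC[C@H]1c3ccc4c(c3O[C@@H]21)C[C@@H](O)C(C)(C)O4
A3 | alternative 2 | (3E)-1-diazo-4-[(3R)-7-(triisopropylsilyloxy)chroman-3-yl]but-3-en-2-one | [N-]=[N+]=CC(=O)/C=C/[C@@H]1COc2cc(O[Si](C(C)C)(C(C)C)C(C)C)ccc2C1
A4 | alternative 2 | triisopropyl({3-[(4R)-2,2,5,5-tetramethyl-1,3-dioxolan-4-yl]prop-1-yn-1-yl}oxy)silane | CC(C)[Si](C(C)C)(C(C)C)OC#CC[C@H]1OC(C)(C)OC1(C)C
A5 | alternative 2 | 2-{[(4R)-2,2,5,5-tetramethyl-1,3-dioxolan-4-yl]methyl}-3-(triisopropylsilyloxy)-6-[(3R)-7-(triisopropylsilyloxy)chroman-3-yl]phenol | Oc1c(C[C@H]2OC(C)(C)OC2(C)C)c(O[Si](C(C)C)(C(C)C)C(C)C)ccc1[C@@H]3COc4cc(O[Si](C(C)C)(C(C)C)C(C)C)ccc4C3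
A6 | alternative 3 | methyl 2-diazo-2-[(3R)-3-(tert-butyldimethylsilyloxy)-5-{[5-(tert-butyldimethylsilyloxy)-2,2-dimethyl-2H-chromen-6-yl]methoxy}-2,2-dimethylchroman-6-yl]acetate | COC(=O)C(=[N+]=[N-])c1ccc2OC(C)(C)[C@H](O[Si](C)(C)C(C)(C)C)Cc2c1OCc1ccc2OC(C)(C)C=Cc2c1O[Si](C)(C)C(C)(C)C
A7 | alternative 3 | methyl cis-2-[5-(tert-butyldimethylsilyloxy)-2,2-dimethyl-2H-chromen-6-yl]-2,3-dihydrobenzofuran-3-carboxylate fused with ring F (silyl ether of the (R)-carbinol) | COC(=O)[C@H]1c2ccc3OC(C)(C)[C@H](O[Si](C)(C)C(C)(C)C)Cc3c2O[C@H]1c1ccc2OC(C)(C)C=Cc2c1O[Si](C)(C)C(C)(C)C
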